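**Strategy**

The route rests on the C4a–C5 bond of the cyclohexenol ring (chromenone numbering), made last. The key step exploits the 2-alkyl-4-pyrone ring: its C4 carbonyl is basic, and once it is protonated the C8 hydrogens become acidic, so that a dienol forms which is nucleophilic at C4a. A chiral phosphoric acid should use this to close the carbocycle onto a tethered aldehyde, set the C5 carbinol centre and restore the pyrone in one operation. The precursor is an achiral 2,6-dialkyl-4-pyrone with a 4-oxobutyl arm, built by two lateral alkylations of 2,6-dimethyl-4-pyrone; the Z-alkene comes from a commercial pheromone alcohol.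

Key step: step 5

Assumption: the facial sense of the chiral phosphoric acid in step 5 cannot be fixed from a model, so the TRIP enantiomer that proves to lead to the (5S) carbinol is the one taken; atoms are numbered as in 4H-chromen-4-one.

**Route**

Step 1
Reactants: 1 (Z)-hexadec-11-en-1-ol
Product: 2 (5Z)-16-iodohexadec-5-ene
Conditions: I2, PPh3, imidazole, CH2Cl2, 0 °C → rt, dark
Reagents that add atoms: iodine, II
Why: Appel iodination replaces the primary hydroxyl by iodide through SN2 attack on the oxyphosphonium ion and should leave the remote Z-alkene untouched when run cold and in the dark.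

Step 2
Reactants: 2 (5Z)-16-iodohexadec-5-ene; 3 2,6-dimethyl-4H-pyran-4-one (in excess)
Product: 5 2-[(12Z)-heptadec-12-en-1-yl]-6-methyl-4H-pyran-4-one, via lithium dienolate 4 (not isolated)
Conditions: 3 (2.5 equiv), LDA (commercial solution, 2.4 equiv), THF, −78 °C; then 2 (1.0 equiv), DMPU, −78 → −20 °C
Reagents that add atoms: none
Why: Lateral lithiation of a 2-methyl-4-pyrone gives a dienolate that primary iodides alkylate at the exocyclic carbon (vinylogous enolate alkylation), and the excess of the cheap symmetrical pyrone should hold back a second alkylation.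

Step 3
Reactants: 5 2-[(12Z)-heptadec-12-en-1-yl]-6-methyl-4H-pyran-4-one; 6 3-bromo-1,1-dimethoxypropane
Product: 8 2-(4,4-dimethoxybutyl)-6-[(12Z)-heptadec-12-en-1-yl]-4H-pyran-4-one, via lithium dienolate 7 (not isolated)
Conditions: LDA (commercial solution, 1.1 equiv), THF, −78 °C; then 6 (2 equiv), DMPU, −78 → −10 °C
Reagents that add atoms: none
Why: Kinetic lateral lithiation with a hindered amide base should take the CH3 group in preference to the chain CH2, as in the stepwise alkylation of 2,6-lutidine, and SN2 alkylation of the dienolate then completes the masked four-carbon aldehyde arm.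

Step 4
Reactants: 8 2-(4,4-dimethoxybutyl)-6-[(12Z)-heptadec-12-en-1-yl]-4H-pyran-4-one
Product: 9 4-{6-[(12Z)-heptadec-12-en-1-yl]-4-oxo-4H-pyran-2-yl}butanal
Conditions: AcOH/THF/H2O (3:1:1), 40 °C
Reagents that add atoms: water, O
Why: Acid-catalysed hydrolysis of the dimethyl acetal frees the aldehyde, and acetic acid is too weak to protonate the pyrone carbonyl, so the ring closure of step 5 should not start here without stereocontrol.

Step 5
Reactants: 9 4-{6-[(12Z)-heptadec-12-en-1-yl]-4-oxo-4H-pyran-2-yl}butanal
Product: 12 (5S)-2-[(12Z)-heptadec-12-en-1-yl]-5-hydroxy-5,6,7,8-tetrahydro-4H-chromen-4-one, via pyran-2-ylidene dienol 10 (not isolated), via 4a-H keto tautomer 11 (not isolated)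
Conditions: TRIP [3,3'-bis(2,4,6-triisopropylphenyl)-BINOL hydrogen phosphate] (10 mol %; enantiomer chosen for the 5S configuration), 4 Å MS, PhMe (0.02 M), 50 °C
Reagents that add atoms: none
Why: Proposed new method: the acid should protonate the basic C4 carbonyl of 9, and its phosphate should then take a proton from the CH2 next to the ring (the anhydrobase behaviour known for 2-alkyl-4-oxypyrylium ions) to give dienol 10, whose C4a adds to the acid-bound aldehyde to give 11, after which a proton shift from C4a to C8 restores the pyrone; direct attack of the same carbon of the unchanged pyrone on the activated aldehyde (Friedel–Crafts hydroxyalkylation) leads to the same product. The closest known reaction types are chiral Brønsted acid-catalysed intramolecular aldol and carbonyl-ene cyclisations of tethered carbonyl compounds. The carbocycle closes in a 6-(enolexo)-exo-trig mode. The C5 stereocentre is set by the catalyst, whose phosphate bridges the dienol O–H and the aldehyde oxygen in a cyclic transition state inside the chiral pocket, so that one aldehyde face is presented to C4a. The step needs site selectivity (C4a against the exocyclic C8, and the arm-side dienol against the chain-side dienol) and chemoselectivity against intermolecular aldol reaction: attack through C8 would need a four-membered ring, the chain-side dienol has no electrophile in reach and reverts to 9, and high dilution holds back the intermolecular path.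

**Compound list**

1 | (Z)-hexadec-11-en-1-ol | CCCC/C=C\CCCCCCCCCCO | starting material
2 | (5Z)-16-iodohexadec-5-ene | CCCC/C=C\CCCCCCCCCCI | intermediate
3 | 2,6-dimethyl-4H-pyran-4-one | Cc1cc(=O)cc(C)o1 | starting material
4 | lithium 2-methyl-6-methylidene-6H-pyran-4-olate (lithium dienolate of 3) | C=C1C=C(O[Li])C=C(C)O1 | intermediate
5 | 2-[(12Z)-heptadec-12-en-1-yl]-6-methyl-4H-pyran-4-one | CCCC/C=C\CCCCCCCCCCCc1cc(=O)cc(C)o1 | intermediate
6 | 3-bromo-1,1-dimethoxypropane | COC(CCBr)OC | starting material
7 | lithium 2-[(12Z)-heptadec-12-en-1-yl]-6-methylidene-6H-pyran-4-olate (lithium dienolate of 5) | C=C1C=C(O[Li])C=C(CCCCCCCCCCC/C=C\CCCC)O1 | intermediate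
8 | 2-(4,4-dimethoxybutyl)-6-[(12Z)-heptadec-12-en-1-yl]-4H-pyran-4-one | COC(CCCc1cc(=O)cc(CCCCCCCCCCC/C=C\CCCC)o1)OC | intermediate
9 | 4-{6-[(12Z)-heptadec-12-en-1-yl]-4-oxo-4H-pyran-2-yl}butanal | O=CCCCc1cc(=O)cc(CCCCCCCCCCC/C=C\CCCC)o1 | intermediate
10 | 4-{(2E)-6-[(12Z)-heptadec-12-en-1-yl]-4-hydroxy-2H-pyran-2-ylidene}butanal (arm cis to the ring CH) | O=CCC/C=C1\C=C(O)C=C(CCCCCCCCCCC/C=C\CCCC)O1 | intermediate
11 | (5S)-2-[(12Z)-heptadec-12-en-1-yl]-5-hydroxy-4a,5,6,7-tetrahydro-4H-chromen-4-one (C4a not defined) | O[C@H]1CCC=C2OC(CCCCCCCCCCC/C=C\CCCC)=CC(=O)C12 | intermediate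
12 | (5S)-2-[(12Z)-heptadec-12-en-1-yl]-5-hydroxy-5,6,7,8-tetrahydro-4H-chromen-4-one | CCCC/C=C\CCCCCCCCCCCc1cc(=O)c2c(o1)CCC[C@@H]2O | target

**Count**

Total step count: 5. Longest linear sequence: 5 steps (1 → 2 → 5 → 8 → 9 → 12).

**Steps most likely to fail**

1. Step 5 (proposed new method).
   - What may go wrong: the dienol may form too slowly under the weak chiral acid; the catalyst may stay bound to the pyrone carbonyl; the ring may close with poor facial selectivity; or the carbinol may lose its configuration through retro-aldol reopening.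
   - Fallback: the ring is closed at the ketone oxidation level with a stoichiometric dienolate, and the stereocentre is set afterwards by reagent control. It sets out from 9 and comes back at 12.
   - Pinnick oxidation (NaClO2, NaH2PO4, 2-methyl-2-butene, t-BuOH/H2O) would give 4-{6-[(12Z)-heptadec-12-en-1-yl]-4-oxo-4H-pyran-2-yl}butanoic acid F1. MeI/K2CO3 in DMF would give its methyl ester, methyl 4-{6-[(12Z)-heptadec-12-en-1-yl]-4-oxo-4H-pyran-2-yl}butanoate F2.
   - LiHMDS (2.2 equiv, THF, −78 °C → rt) would form the lateral dienolate, which attacks the ester through C4a in a Dieckmann condensation. Attack through C8 would need a cyclobutanone, and deprotonation of the new 1,3-dicarbonyl unit drives the closure. Work-up should give 2-[(12Z)-heptadec-12-en-1-yl]-7,8-dihydro-4H-chromene-4,5(6H)-dione F3.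
   - Noyori transfer hydrogenation with RuCl[(S,S)-TsDPEN](p-cymene) in HCO2H/Et3N does not touch the isolated alkene. It should reduce the C5 ketone to the (S) alcohol in the sense known for 1-tetralone, which gives 12.

2. Step 3.
   - What may go wrong: at the temperature the SN2 step needs, proton transfer may move the lithium from the methyl-derived position to the CH2 of the long chain (loss of site selectivity), and the base may eliminate HBr from 6.
   - Fallback: a more reactive electrophile is taken up at −78 °C under kinetic control, and the aldehyde is reached by a change of oxidation state instead of acetal hydrolysis. It sets out from 5 and comes back at 9, so step 4 is not needed.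
   - LDA at −78 °C followed by allyl bromide would give 2-(but-3-en-1-yl)-6-[(12Z)-heptadec-12-en-1-yl]-4H-pyran-4-one F4.
   - 9-BBN hydroborates a terminal alkene much faster than a 1,2-disubstituted one; oxidation with NaBO3·4H2O would then give 2-[(12Z)-heptadec-12-en-1-yl]-6-(4-hydroxybutyl)-4H-pyran-4-one F5.
   - Dess–Martin periodinane (NaHCO3, CH2Cl2) would give 9.

3. Step 2.
   - What may go wrong: slow substitution of the unactivated iodide by the dienolate; a second alkylation after proton exchange between product and dienolate; and self-condensation of the lithiated pyrone on warming.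
   - Fallback: the pyrone ring is built around the chain by 1,3,5-triketone chemistry. It sets out from 2 and comes back at 5.
   - The dianion of acetylacetone (NaH, then n-BuLi, THF, 0 °C) would be alkylated by 2 at the terminal carbon to give (Z)-henicos-16-ene-2,4-dione F6.
   - The dianion of this diketone (LDA, THF) would be acylated at the methyl terminus with ethyl acetate to give (Z)-tricos-18-ene-2,4,6-trione F7.
   - Acid-catalysed cyclodehydration (TsOH, PhMe, 80 °C) would give 5.

Further compounds
F1 | step 5 | 4-{6-[(12Z)-heptadec-12-en-1-yl]-4-oxo-4H-pyran-2-yl}butanoic acid | OC(=O)CCCc1cc(=O)cc(CCCCCCCCCCC/C=C\CCCC)o1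
F2 | step 5 | methyl 4-{6-[(12Z)-heptadec-12-en-1-yl]-4-oxo-4H-pyran-2-yl}butanoate | COC(=O)CCCc1cc(=O)cc(CCCCCCCCCCC/C=C\CCCC)o1
F3 | step 5 | 2-[(12Z)-heptadec-12-en-1-yl]-7,8-dihydro-4H-chromene-4,5(6H)-dione | O=C1CCCc2oc(CCCCCCCCCCC/C=C\CCCC)cc(=O)c12
F4 | step 3 | 2-(but-3-en-1-yl)-6-[(12Z)-heptadec-12-en-1-yl]-4H-pyran-4-one | C=CCCc1cc(=O)cc(CCCCCCCCCCC/C=C\CCCC)o1
F5 | step 3 | 2-[(12Z)-heptadec-12-en-1-yl]-6-(4-hydroxybutyl)-4H-pyran-4-one | OCCCCc1cc(=O)cc(CCCCCCCCCCC/C=C\CCCC)o1
F6 | step 2 | (Z)-henicos-16-ene-2,4-dione | CCCC/C=C\CCCCCCCCCCCC(=O)CC(=O)C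
F7 | step 2 | (Z)-tricos-18-ene-2,4,6-trione | CCCC/C=C\CCCCCCCCCCCC(=O)CC(=O)CC(=O)C
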